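At early times the isomer of the product already reads 85.2% in the amber run at 10.0 s, and afterwards it sinks slowly, so whoever takes over this bench finds a new flask that is steadily losing isomer.

| flask | starting material | catalyst | remark | time |
|---|---|---|---|---|
| blue | 0.093 M | 0.25 mol% | run made earlier |  |
| amber | 0.093 M | 0.38 mol% | run made earlier |  |
| teal | 0.14 M | 0.5 mol% | run made earlier |  |
| flask | 0.093 M | 0.5 mol% |  | 2.0 min |

| run | time / s | target / % | isomer of the product / % |
|---|---|---|---|
| blue | 10.0 | 3.3 | 82.1 |
| blue | 12.0 | 3.9 | 83.0 |
| blue | 20.0 | 4.0 | 79.5 |
| blue | 30.0 | 2.7 | 79.4 |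
| blue | 50.0 | 3.7 | 75.1 |
| blue | 80.0 | 2.3 | 68.6 |
| amber | 10.0 | 3.3 | 85.2 |
| amber | 12.0 | 2.3 | 83.8 |
| amber | 20.0 | 4.0 | 83.0 |
| amber | 30.0 | 1.6 | 79.3 |
| amber | 40.0 | 0.3 | 76.7 |
| amber | 60.0 | 2.7 | 73.2 |
| amber | 80.0 | 2.5 | 68.6 |
| teal | 15.0 | 2.9 | 85.1 |
| teal | 30.0 | 4.3 | 80.7 |
| teal | 40.0 | 3.6 | 80.4 |
| teal | 60.0 | 3.2 | 74.4 |
| teal | 80.0 | 1.1 | 67.9 |

(each reading ± 1 percentage point)

- the analysis behind the earlier runs scatters by 1 percentage point, standard deviation
- a reading or a percentage of target counts all its forms, free or not

* target present at 2.0 min, in percent of the starting material charged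
* isomer of the product present at 2.0 min, in percent of the starting material charged
* uncatalysed product present at 2.0 min, in percent of the starting material charged

Leave the catalyst in the new flask alone: at 80.0 s the blue and amber runs read 68.6% and 68.6% of isomer, although amber has the higher loading. Read the flask on time instead. I carry amber's first-to-last logarithmic fall on from its last reading:

isomer at 2.0 min = 60.6%

Dividing target by isomer takes time out of the reckoning, so I pool every reading into one target-per-isomer ratio, itself a reading with their scatter, which I treat as a quasi-equilibrium ratio: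

target per isomer = 0.0368

target = 0.0368 × 60.6% = 2.23%

rest of the charge = 37.2%

That rest is the part of the charge I do not read; it holds the uncatalysed product and whatever else stands beside it.

The forecast says 2.3% target, 60% isomer and 36% uncatalysed product: "Any lingering starting material would lower this".

The new flask gives 2.11%, 60.9% and 33.6%.

    starting material → uncatalysed product (k = 0.0634 s⁻¹)
    starting material + target ⇌ idle adduct, settled at all times (K = 8.98 M⁻¹)
    starting material + catalyst ⇌ target + catalyst, rate k3*[starting material]*[catalyst] forward; the back reaction follows from the equilibrium constant (K = 0.610, k = 534 M⁻¹ s⁻¹)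
    isomer of the product + catalyst ⇌ starting material + catalyst, rate k4*[catalyst]*[isomer of the product] forward; the back reaction follows from the equilibrium constant (k = 228 M⁻¹ s⁻¹)
    target ⇌ isomer of the product (K = 29.1, k = 0.0105 s⁻¹)

Applied to the flask's isomer, the ratio gives 2.24% target against 2.11% found, and the flask still holds 3.3% starting material and 0.114% idle adduct beside its uncatalysed product. The neighbouring flask has the same charge but is read at 3.0 min. It holds 50.4% isomer, so the ratio gives 1.85% target against 1.73% found. Its rest by the same reckoning is 47.7%. The neighbouring flask holds 45.1% uncatalysed product, 2.8% starting material and 0.0778% idle adduct.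

The runs stem from a simulated flask with constants of no real substance; scatter was added.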